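Slowness is what the autumn run shows first: with 0.2 mol% precatalyst it holds 10.3% left-handed product after 40.0 h. Your flask looks nearly the same, with the same loading, but autumn has half of its coupling partner and your flask runs for 3.0 d.

common to all: left-handed substrate 0.10 M; right-handed substrate 0.10 M

| run | coupling partner | precatalyst | remark | time |
|---|---|---|---|---|
| midnight | 3 equiv | 0.13 mol% | run made earlier |  |
| winter | 3 equiv | 0.3 mol% | run made earlier |  |
| autumn | 1.5 equiv | 0.2 mol% | run made earlier |  |
| flask | 3.00 equiv | 0.2 mol% |  | 3.0 d |

- midnight (time / h: left-handed product / %, right-handed product / %): 3.00: 0.1, 0.3; 6.00: 0.7, 0; 10.0: 1.3, 0; 15.0: 2.6, 0.4; 25.0: 5.6, 1.0; 40.0: 14.0, 0.5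
- winter (time / h: left-handed product / %, right-handed product / %): 3.00: 0.7, 0; 8.00: 1.2, 0; 15.0: 5.3, 0.1; 25.0: 13.0, 1.7; 30.0: 17.1, 1.3; 40.0: 24.0, 1.5
- autumn (time / h: left-handed product / %, right-handed product / %): 3.00: 0, 0.7; 6.00: 0.8, 0.4; 12.0: 0.7, 0.4; 25.0: 4.7, 0.1; 40.0: 10.3, 0

(standard deviation of a reading: 0.5 percentage points)

- free catalyst is single-handed; left-handed substrate and right-handed substrate are mirror images of each other, charged as a racemate, each of them at the stated concentration
- the analysis behind the earlier runs scatters by 0.5 percentage points, standard deviation
- an excess is the difference of the two amounts in percent of their sum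
- an excess is below zero if the other one leads

- left-handed product and right-handed product together, in percent of the left-handed substrate and right-handed substrate charged together, at 3.0 d
- excess of left-handed product over right-handed product in the product at 3.0 d
- whether the exchange between left-handed substrate and right-handed substrate keeps pace with the reaction: how far the product's excess at 3.0 d gets from its value without exchange to its value with instant exchange (above 80% keeps pace, below 20% hardly takes part, else lags behind)

To compare them, I use exposure: minus the natural logarithm of the share of the left-handed substrate's charge not found as left-handed product. Per unit loading, winter's exposure at 3 equiv after 40.0 h is twice autumn's at 1.5 equiv after the same time. As a reading, then, the loss of left-handed substrate looks pseudo-first-order in c(left-handed substrate), with a rate constant following c(coupling partner). My reckoning divides by the equivalents and takes the growth with time from winter: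

Autumn exposure: 0.231; per equivalent: 0.154

Winter exposure at 25.0 h and 40.0 h: 0.301 and 0.654

Power of time: 1.65

At the asked time, w = 0.406

This w is the exposure per equivalent of coupling partner at 0.2 mol% precatalyst and 3.0 d. For your flask:

Exposure: 1.22; left-handed product: 35.2%

So your flask should end far beyond autumn, with an exposure greater than autumn's 0.231, through twice the coupling partner and the longer time.

The forecast gives 37% product (31% to 44%), an excess of 84% (75% to 92%), and exchange that hardly takes part, holding that “exchange looks minor”.

    left-handed substrate ⇌ right-handed substrate (k = 0.00730 h⁻¹)
    2 free catalyst → spent catalyst (k = 23.0 M⁻¹ h⁻¹)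
    coupling partner + free catalyst + left-handed substrate → free catalyst + left-handed product (k = 1300 M⁻² h⁻¹)
    coupling partner + free catalyst + right-handed substrate → free catalyst + right-handed product (k = 74.0 M⁻² h⁻¹)
    precatalyst → free catalyst (k = 0.00900 h⁻¹)

Your flask gives 39.9% product at an excess of 84.6%, both inside the forecast's ranges. But its exchange lags behind: it gets 28% of the way, more than the 20% mark. Your flask holds 36.8% left-handed product, an exposure of 1.33, more than the reckoned 1.22. For the neighbour with 1.80 equiv coupling partner, the same w gives an exposure of 0.730, hence 25.9% left-handed product. At 3.00 d that neighbour holds 25.9% left-handed product.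

(The runs were computed with constants of no real substance, noise included.)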